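## Retrosynthetic overview

1. Target 24 ⇐ phenol deprotection, Luche reduction at C7 and acylation at O4 ⇐ diol enone 19 + protected vanilloyl chloride 21; 19 ⇐ ene-dione 18 by hydroxyl-directed reduction of the C4 ketone.
2. 18 ⇐ bis(methyl enol ether) cycloheptatriene 16 (hydrolysis, which also installs C3a–H) ⇐ dihydroazulenone 14 (Wolff–Kishner removal of the C1 carbonyl).
3. Key disconnection: 14 ⇐ α-methyl-α-diazoketone 12 by intramolecular Buchner reaction. One operation closes the five-membered ring (C8a–C3a), creates the quaternary C8a and expands the benzene ring by one carbon to the seven-membered ring.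
4. Enabling feature: the seven-membered-ring atoms C3a, C4(O), C5=C6(CH3), C7(O) and C8 are the six carbons of a 2,5-dimethoxy-4-methylphenyl ring with its oxygen and methyl substituents in place; C8a (angular CH3) is the carbenoid carbon inserted between C3a and C8.
5. 12 ⇐ (R)-β-silyloxy acid 10 ⇐ enoate 6 (asymmetric conjugate borylation sets C3, which then controls C8a) ⇐ keto ester 1 + aryl bromide 3. Ring order: arene (bought) → five- and seven-membered rings together in step 7.

Key step: step 7

Remark on the chemistry: all bicyclic compounds carry azulene numbering (C1–C3, C3a, C4–C8, C8a); 14 is drawn as the cycloheptatriene, which equilibrates with its norcaradiene valence tautomer 13.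

## Route

Step 1
Reactants: 1 ethyl 4-methyl-3-oxopentanoate
Product: 2 ethyl (2E)-4-methyl-3-[(trifluoromethanesulfonyl)oxy]pent-2-enoate
Conditions: Tf2O, aq. Me4NOH, hexanes, 5 °C
Reagents that add atoms: trifluoromethanesulfonic anhydride, O=S(=O)(OS(=O)(=O)C(F)(F)F)C(F)(F)F
Why: Stereoselective enol triflate formation: the non-chelated tetramethylammonium enolate of the β-keto ester is O-sulfonylated in its extended form, which places the triflate trans to the ester ((E) geometry; no stereocenter is formed).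

Step 2
Reactants: 3 1-bromo-2,5-dimethoxy-4-methylbenzene; 2 ethyl (2E)-4-methyl-3-[(trifluoromethanesulfonyl)oxy]pent-2-enoate
Product: 6 ethyl (2E)-3-(2,5-dimethoxy-4-methylphenyl)-4-methylpent-2-enoate, via aryllithium 4 (not isolated), via arylzinc chloride 5 (not isolated)
Conditions: 3, n-BuLi, THF, −78 °C; ZnCl2, −78→0 °C; then 2, Pd(OAc)2 (2 mol%), SPhos (4 mol%), THF, 50 °C
Reagents that add atoms: none
Why: Negishi cross-coupling (oxidative addition of zerovalent palladium into the vinyl C–OTf bond, transmetalation from zinc, reductive elimination) replaces the triflate by the aryl group with retention of alkene geometry, so the aryl group ends trans to the ester.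

Step 3
Reactants: 6 ethyl (2E)-3-(2,5-dimethoxy-4-methylphenyl)-4-methylpent-2-enoate
Product: 8 ethyl (3R)-3-(2,5-dimethoxy-4-methylphenyl)-3-hydroxy-4-methylpentanoate, via boronate ester 7 (not isolated)
Conditions: B2pin2, CuCl (5 mol%), NaOtBu (10 mol%), Me-DuPhos (6 mol%; the antipode that gives (3S)-7), MeOH (2 equiv), THF, 25 °C; then 30% H2O2, aq. NaHCO3, 0 °C
Reagents that add atoms: hydrogen peroxide, OO
Why: Copper-catalysed enantioselective conjugate borylation of a β,β-disubstituted enoate (borylcupration of one enantiotopic face under control of the chiral bisphosphine, protonation of the copper enolate by MeOH) sets the tertiary stereocenter C3, and oxidation of the C–B bond proceeds with retention to give the (3R) alcohol.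

Step 4
Reactants: 8 ethyl (3R)-3-(2,5-dimethoxy-4-methylphenyl)-3-hydroxy-4-methylpentanoate
Product: 9 ethyl (3R)-3-(2,5-dimethoxy-4-methylphenyl)-4-methyl-3-[(triethylsilyl)oxy]pentanoate
Conditions: Et3SiOTf, 2,6-lutidine, CH2Cl2, 0 °C
Reagents that add atoms: triethylsilyl trifluoromethanesulfonate, CC[Si](CC)(CC)OS(=O)(=O)C(F)(F)F
Why: O-Silylation of the hindered tertiary alcohol with the silyl triflate (silyl ether protection) leaves the stereocenter untouched and removes the O–H group that would otherwise intercept the carbenoid in step 7.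

Step 5
Reactants: 9 ethyl (3R)-3-(2,5-dimethoxy-4-methylphenyl)-4-methyl-3-[(triethylsilyl)oxy]pentanoate
Product: 10 (3R)-3-(2,5-dimethoxy-4-methylphenyl)-4-methyl-3-[(triethylsilyl)oxy]pentanoic acid
Conditions: LiOH·H2O, THF–MeOH–H2O, 40 °C; then 1 M HCl to pH 4, 0 °C
Reagents that add atoms: lithium hydroxide, [Li+].[OH-]
Why: Saponification of the ethyl ester (acyl substitution by hydroxide); the tertiary silyl ether is stable to aqueous LiOH and the silylated β-oxygen cannot undergo retro-aldol cleavage.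

Step 6
Reactants: 10 (3R)-3-(2,5-dimethoxy-4-methylphenyl)-4-methyl-3-[(triethylsilyl)oxy]pentanoic acid
Product: 12 (5R)-2-diazo-5-(2,5-dimethoxy-4-methylphenyl)-6-methyl-5-[(triethylsilyl)oxy]heptan-3-one, via acid chloride 11 (not isolated)
Conditions: 1-chloro-N,N,2-trimethylprop-1-en-1-amine, CH2Cl2, 0→25 °C; then CH3CHN2 (3 equiv, Et2O solution), −20→0 °C
Reagents that add atoms: diazoethane, CC=[N+]=[N-]
Why: Neutral conversion of the acid into its chloride by the α-chloroenamine followed by C-acylation of diazoethane (Arndt–Eistert-type diazoketone synthesis) gives the 2-diazo-3-ketone; a second equivalent of diazoethane takes up the HCl, so the acid-sensitive benzylic silyl ether never meets acid.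

Step 7
Reactants: 12 (5R)-2-diazo-5-(2,5-dimethoxy-4-methylphenyl)-6-methyl-5-[(triethylsilyl)oxy]heptan-3-one
Product: 14 (3R,8aR)-4,7-dimethoxy-6,8a-dimethyl-3-(propan-2-yl)-3-[(triethylsilyl)oxy]-3,8a-dihydroazulen-1(2H)-one, via norcaradiene 13 (not isolated)
Conditions: Rh2(OAc)4 (1 mol%), CH2Cl2, 40 °C, slow addition of 12; filtration through basic alumina
Reagents that add atoms: none
Why: Rh2(OAc)4 converts 12, with loss of N2, into an electrophilic rhodium carbenoid that adds across the C1′–C6′ bond of the electron-rich arene (ipso carbon and the unsubstituted ortho carbon) to give norcaradiene 13, whose disrotatory 6π electrocyclic opening cleaves the former aromatic C1′–C6′ bond and leaves the carbenoid carbon as C8a between C3a and C8 of cycloheptatriene 14. The closest known reaction type is the intramolecular Buchner reaction of 2-diazo-5-arylpentan-3-ones to 8a-methyl-3,8a-dihydroazulen-1(2H)-ones, which also tolerates methoxy-substituted arenes. The five-membered ring closes by C–C bond formation between the carbenoid carbon and the ipso carbon (5-exo mode, as part of the [2+1] addition), whereas the seven-membered ring is not closed from a chain but arises from the benzene ring by this one-carbon ring expansion. The new quaternary stereocenter C8a is controlled by C3: 1,3-allylic strain with the ortho methoxy group holds the small silyloxy group near the arene plane, so the tether and the isopropyl group lie on opposite faces of the arene, the carbenoid adds to the face away from isopropyl, and the C8a methyl ends cis to the silyloxy group (8aR). The step needs chemoselectivity for arene addition over 1,2-hydride shift, C–H insertion and attack on the silyl ether oxygen, and regioselectivity for one ortho carbon; the first should be secured by the very electron-rich arene held in a five-membered-ring transition state next to a quaternary carbon, the second by the methoxy group that blocks the other ortho position.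

Step 8
Reactants: 14 (3R,8aR)-4,7-dimethoxy-6,8a-dimethyl-3-(propan-2-yl)-3-[(triethylsilyl)oxy]-3,8a-dihydroazulen-1(2H)-one
Product: 16 (3R,8aR)-4,7-dimethoxy-6,8a-dimethyl-3-(propan-2-yl)-3-[(triethylsilyl)oxy]-1,2,3,8a-tetrahydroazulene, via hydrazone 15 (not isolated)
Conditions: N2H4·H2O, Et3N, EtOH, 80 °C; then KOtBu, DMSO, 25 °C
Reagents that add atoms: none
Why: Wolff–Kishner reduction in its room-temperature variant (preformed hydrazone, KOtBu in DMSO) removes the only carbonyl group through a diazenyl anion and not through a C1 radical or cation, which could rearrange by vinyl migration; the enol ethers, the silyl ether and both stereocenters are inert to hydrazine and base.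

Step 9
Reactants: 16 (3R,8aR)-4,7-dimethoxy-6,8a-dimethyl-3-(propan-2-yl)-3-[(triethylsilyl)oxy]-1,2,3,8a-tetrahydroazulene
Product: 18 (3R,3aR,8aR)-3-hydroxy-6,8a-dimethyl-3-(propan-2-yl)-1,2,3,3a,8,8a-hexahydroazulene-4,7-dione, via silyl ether dione 17 (not isolated)
Conditions: 0.5 M HCl, THF, 0 °C; then HF·pyridine, pyridine, THF, 0→25 °C
Reagents that add atoms: water, O
Why: Acid hydrolysis of the two methyl enol ethers (C-protonation at C3a and C8, hydration of the oxocarbenium ions, loss of methanol) unmasks the cyclohept-2-ene-1,4-dione and fluoride then cleaves the triethylsilyl ether; the new stereocenter C3a is epimerisable through the enol and should settle in the trans-fused form, in which the C4 carbonyl carbon is anti to the C3 isopropyl group and hydrogen-bonded to the cis C3 hydroxyl.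

Step 10
Reactants: 18 (3R,3aR,8aR)-3-hydroxy-6,8a-dimethyl-3-(propan-2-yl)-1,2,3,3a,8,8a-hexahydroazulene-4,7-dione
Product: 19 (3R,3aS,4S,8aR)-3,4-dihydroxy-6,8a-dimethyl-3-(propan-2-yl)-2,3,3a,4,8,8a-hexahydroazulen-7(1H)-one
Conditions: Me4NBH(OAc)3, MeCN–AcOH (1:1), −30 °C
Reagents that add atoms: none
Why: Evans–Saksena hydroxyl-directed reduction: the C3 hydroxyl exchanges onto boron and delivers hydride intramolecularly to its own face of the C4 carbonyl, giving the 1,3-anti (3R,4S) diol, while the C7 enone carbonyl, which has no directing hydroxyl, is not reduced by the triacetoxyborohydride.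

Step 11
Reactants: 20 4-(acetyloxy)-3-methoxybenzoic acid
Product: 21 4-(acetyloxy)-3-methoxybenzoyl chloride
Conditions: (COCl)2, DMF (cat.), CH2Cl2, 0→25 °C
Reagents that add atoms: oxalyl chloride, ClC(=O)C(Cl)=O
Why: Acid chloride formation with oxalyl chloride under Vilsmeier-type catalysis by DMF; the phenyl acetate is stable to these conditions.

Step 12
Reactants: 19 (3R,3aS,4S,8aR)-3,4-dihydroxy-6,8a-dimethyl-3-(propan-2-yl)-2,3,3a,4,8,8a-hexahydroazulen-7(1H)-one; 21 4-(acetyloxy)-3-methoxybenzoyl chloride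
Product: 22 (3R,3aS,4S,8aR)-3-hydroxy-6,8a-dimethyl-7-oxo-3-(propan-2-yl)-1,2,3,3a,4,7,8,8a-octahydroazulen-4-yl 4-(acetyloxy)-3-methoxybenzoate
Conditions: Et3N, DMAP, CH2Cl2, 0→25 °C
Reagents that add atoms: none
Why: DMAP-catalysed acylation (nucleophilic catalysis through the N-acylpyridinium ion) esterifies the secondary allylic C4 hydroxyl, while the tertiary C3 hydroxyl is too hindered to react; no stereocenter is changed.

Step 13
Reactants: 22 (3R,3aS,4S,8aR)-3-hydroxy-6,8a-dimethyl-7-oxo-3-(propan-2-yl)-1,2,3,3a,4,7,8,8a-octahydroazulen-4-yl 4-(acetyloxy)-3-methoxybenzoate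
Product: 23 (3R,3aS,4S,7R,8aR)-3,7-dihydroxy-6,8a-dimethyl-3-(propan-2-yl)-1,2,3,3a,4,7,8,8a-octahydroazulen-4-yl 4-(acetyloxy)-3-methoxybenzoate
Conditions: NaBH4, CeCl3·7H2O, MeOH, −78 °C
Reagents that add atoms: none
Why: Luche 1,2-reduction of the enone; hydride should add to the C7 carbonyl from the face opposite to the angular C8a methyl group, which is 1,3 to the carbonyl carbon, giving the (7R) alcohol cis to that methyl, and the esters are not reduced at this temperature.

Step 14
Reactants: 23 (3R,3aS,4S,7R,8aR)-3,7-dihydroxy-6,8a-dimethyl-3-(propan-2-yl)-1,2,3,3a,4,7,8,8a-octahydroazulen-4-yl 4-(acetyloxy)-3-methoxybenzoate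
Product: 24 (3R,3aS,4S,7R,8aR)-3,7-dihydroxy-6,8a-dimethyl-3-(propan-2-yl)-1,2,3,3a,4,7,8,8a-octahydroazulen-4-yl 4-hydroxy-3-methoxybenzoate
Conditions: K2CO3 (0.2 equiv), MeOH, 0 °C
Reagents that add atoms: none
Why: Base-catalysed transesterification (methanolysis) cleaves the activated phenyl acetate far faster than the hindered secondary aryl ester, and the phenoxide formed deactivates that ester further; no stereocenter is affected.

## Compound list

1 | ethyl 4-methyl-3-oxopentanoate | CCOC(=O)CC(=O)C(C)C | starting material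
2 | ethyl (2E)-4-methyl-3-[(trifluoromethanesulfonyl)oxy]pent-2-enoate | CCOC(=O)/C=C(/OS(=O)(=O)C(F)(F)F)C(C)C | intermediate
3 | 1-bromo-2,5-dimethoxy-4-methylbenzene | COc1cc(C)c(OC)cc1Br | starting material
4 | (2,5-dimethoxy-4-methylphenyl)lithium | [Li]c1cc(OC)c(C)cc1OC | intermediate
5 | (2,5-dimethoxy-4-methylphenyl)zinc chloride | Cl[Zn]c1cc(OC)c(C)cc1OC | intermediate
6 | ethyl (2E)-3-(2,5-dimethoxy-4-methylphenyl)-4-methylpent-2-enoate | CCOC(=O)/C=C(/c1cc(OC)c(C)cc1OC)C(C)C | intermediate
7 | ethyl (3S)-3-(2,5-dimethoxy-4-methylphenyl)-4-methyl-3-(4,4,5,5-tetramethyl-1,3,2-dioxaborolan-2-yl)pentanoate | CCOC(=O)C[C@@](B1OC(C)(C)C(C)(C)O1)(C(C)C)c1cc(OC)c(C)cc1OC | intermediate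
8 | ethyl (3R)-3-(2,5-dimethoxy-4-methylphenyl)-3-hydroxy-4-methylpentanoate | CCOC(=O)C[C@@](O)(C(C)C)c1cc(OC)c(C)cc1OC | intermediate
9 | ethyl (3R)-3-(2,5-dimethoxy-4-methylphenyl)-4-methyl-3-[(triethylsilyl)oxy]pentanoate | CCOC(=O)C[C@@](O[Si](CC)(CC)CC)(C(C)C)c1cc(OC)c(C)cc1OC | intermediate
10 | (3R)-3-(2,5-dimethoxy-4-methylphenyl)-4-methyl-3-[(triethylsilyl)oxy]pentanoic acid | OC(=O)C[C@@](O[Si](CC)(CC)CC)(C(C)C)c1cc(OC)c(C)cc1OC | intermediate
11 | (3R)-3-(2,5-dimethoxy-4-methylphenyl)-4-methyl-3-[(triethylsilyl)oxy]pentanoyl chloride | ClC(=O)C[C@@](O[Si](CC)(CC)CC)(C(C)C)c1cc(OC)c(C)cc1OC | intermediate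
12 | (5R)-2-diazo-5-(2,5-dimethoxy-4-methylphenyl)-6-methyl-5-[(triethylsilyl)oxy]heptan-3-one | CC(=[N+]=[N-])C(=O)C[C@@](O[Si](CC)(CC)CC)(C(C)C)c1cc(OC)c(C)cc1OC | intermediate
13 | norcaradiene valence tautomer of 14 (cyclopropane C3a–C8–C8a, 4,7-dimethoxycyclohexa-4,6-diene; C3 and C8a as in 14) | C[C@]12C(=O)C[C@@](O[Si](CC)(CC)CC)(C(C)C)[C@]13C(OC)=CC(C)=C(OC)[C@H]23 | intermediate
14 | (3R,8aR)-4,7-dimethoxy-6,8a-dimethyl-3-(propan-2-yl)-3-[(triethylsilyl)oxy]-3,8a-dihydroazulen-1(2H)-one | C[C@]12C(=O)C[C@@](O[Si](CC)(CC)CC)(C(C)C)C1=C(OC)C=C(C)C(OC)=C2 | intermediate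
15 | (3R,8aR)-1-hydrazinylidene-4,7-dimethoxy-6,8a-dimethyl-3-(propan-2-yl)-3-[(triethylsilyl)oxy]-1,2,3,8a-tetrahydroazulene | C[C@]12C(=NN)C[C@@](O[Si](CC)(CC)CC)(C(C)C)C1=C(OC)C=C(C)C(OC)=C2 | intermediate
16 | (3R,8aR)-4,7-dimethoxy-6,8a-dimethyl-3-(propan-2-yl)-3-[(triethylsilyl)oxy]-1,2,3,8a-tetrahydroazulene | C[C@]12CC[C@@](O[Si](CC)(CC)CC)(C(C)C)C1=C(OC)C=C(C)C(OC)=C2 | intermediate
17 | (3R,3aR,8aR)-6,8a-dimethyl-3-(propan-2-yl)-3-[(triethylsilyl)oxy]-1,2,3,3a,8,8a-hexahydroazulene-4,7-dione | C[C@]12CC[C@@](O[Si](CC)(CC)CC)(C(C)C)[C@@H]1C(=O)C=C(C)C(=O)C2 | intermediate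
18 | (3R,3aR,8aR)-3-hydroxy-6,8a-dimethyl-3-(propan-2-yl)-1,2,3,3a,8,8a-hexahydroazulene-4,7-dione | C[C@]12CC[C@@](O)(C(C)C)[C@@H]1C(=O)C=C(C)C(=O)C2 | intermediate
19 | (3R,3aS,4S,8aR)-3,4-dihydroxy-6,8a-dimethyl-3-(propan-2-yl)-2,3,3a,4,8,8a-hexahydroazulen-7(1H)-one | C[C@]12CC[C@@](O)(C(C)C)[C@@H]1[C@@H](O)C=C(C)C(=O)C2 | intermediate
20 | 4-(acetyloxy)-3-methoxybenzoic acid | CC(=O)Oc1ccc(C(O)=O)cc1OC | starting material
21 | 4-(acetyloxy)-3-methoxybenzoyl chloride | CC(=O)Oc1ccc(C(Cl)=O)cc1OC | intermediate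
22 | (3R,3aS,4S,8aR)-3-hydroxy-6,8a-dimethyl-7-oxo-3-(propan-2-yl)-1,2,3,3a,4,7,8,8a-octahydroazulen-4-yl 4-(acetyloxy)-3-methoxybenzoate | C[C@]12CC[C@@](O)(C(C)C)[C@@H]1[C@@H](OC(=O)c1ccc(OC(C)=O)c(OC)c1)C=C(C)C(=O)C2 | intermediate
23 | (3R,3aS,4S,7R,8aR)-3,7-dihydroxy-6,8a-dimethyl-3-(propan-2-yl)-1,2,3,3a,4,7,8,8a-octahydroazulen-4-yl 4-(acetyloxy)-3-methoxybenzoate | C[C@]12CC[C@@](O)(C(C)C)[C@@H]1[C@@H](OC(=O)c1ccc(OC(C)=O)c(OC)c1)C=C(C)[C@H](O)C2 | intermediate
24 | (3R,3aS,4S,7R,8aR)-3,7-dihydroxy-6,8a-dimethyl-3-(propan-2-yl)-1,2,3,3a,4,7,8,8a-octahydroazulen-4-yl 4-hydroxy-3-methoxybenzoate | COc1cc(C(=O)O[C@H]2C=C(C)[C@H](O)C[C@@]3(C)CC[C@@](O)(C(C)C)[C@H]23)ccc1O | target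

## Step count and risks

Total step count: 14. Longest linear sequence: 13 steps (steps 1–10 and 12–14, from 1).

Steps most likely to fail:

1. Step 7. The α-methyl rhodium carbenoid may be consumed by 1,2-hydride shift to the vinyl ketone, by C–H insertion into the isopropyl methine or by attack on the silyl ether oxygen before it adds to the arene, and facial discrimination at C8a may be incomplete. Fallback, in which the quaternary centre is made after the cycloaddition instead of during it: it sets out from acid 10, whose chloride 11 would be treated with diazomethane to give the terminal diazoketone (4R)-1-diazo-4-(2,5-dimethoxy-4-methylphenyl)-5-methyl-4-[(triethylsilyl)oxy]hexan-2-one F1. Rh2(OAc)4 in CH2Cl2 would convert it, in the unsubstituted and best-precedented form of the Buchner reaction, into the 8a-unsubstituted dihydroazulenone (3R)-4,7-dimethoxy-6-methyl-3-(propan-2-yl)-3-[(triethylsilyl)oxy]-3,8a-dihydroazulen-1(2H)-one F2. Its extended potassium enolate (KHMDS, THF, −78 °C) would be C-methylated with MeI at C8a on the face opposite to the isopropyl group, which comes back to the route at 14.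

2. Step 9. Acid may ionise the tertiary allylic silyloxy group at C3 (loss of the C3 oxygen and formation of a dienone) faster than it protonates the hindered C3a=C4 enol ether, and equilibration at C3a may stop short of the trans-fused epimer. Fallback, an oxidative unmasking under buffered conditions followed by reductive dehalogenation: it sets out from 16, which with N-bromosuccinimide (2.2 equiv) and NaHCO3 in aqueous THF at 0 °C would give the α,α′-dibromo dione (3R,8aR)-3a,8-dibromo-6,8a-dimethyl-3-(propan-2-yl)-3-[(triethylsilyl)oxy]-1,2,3,3a,8,8a-hexahydroazulene-4,7-dione F3 (bromide epimers) without any protic acid. Bu3SnH with AIBN in toluene at 80 °C would remove both bromine atoms through α-keto radicals, with hydrogen delivered to C3a at the less hindered face, and comes back to the route at 17, which is desilylated as in step 9.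

3. Step 3. Borylcupration of the hindered β-isopropyl β-(ortho-methoxyaryl) enoate may be slow, and enantiofacial discrimination may be low. Fallback, a reagent-controlled epoxidation in place of the conjugate borylation: it sets out from 6. DIBAL-H (CH2Cl2, −78 °C) would give the allylic alcohol (2E)-3-(2,5-dimethoxy-4-methylphenyl)-4-methylpent-2-en-1-ol F4. Sharpless asymmetric epoxidation (Ti(OiPr)4, D-(−)-diethyl tartrate, t-BuOOH, 4 Å molecular sieves, CH2Cl2, −20 °C) would give the epoxy alcohol [(2R,3R)-3-(2,5-dimethoxy-4-methylphenyl)-3-(propan-2-yl)oxiran-2-yl]methanol F5. Hydroxyl-directed opening at C2 with Red-Al (THF, 0 °C) would give the 1,3-diol (3R)-3-(2,5-dimethoxy-4-methylphenyl)-4-methylpentane-1,3-diol F6. Oxidation of the primary alcohol (TEMPO, NaOCl cat., NaClO2, pH 6.7 buffer, MeCN) would give the hydroxy acid (3R)-3-(2,5-dimethoxy-4-methylphenyl)-3-hydroxy-4-methylpentanoic acid F7. O-Ethylation (EtI, K2CO3, DMF) comes back to the route at 8.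

Further compounds
F1 | step 7 | (4R)-1-diazo-4-(2,5-dimethoxy-4-methylphenyl)-5-methyl-4-[(triethylsilyl)oxy]hexan-2-one | [N-]=[N+]=CC(=O)C[C@@](O[Si](CC)(CC)CC)(C(C)C)c1cc(OC)c(C)cc1OC
F2 | step 7 | (3R)-4,7-dimethoxy-6-methyl-3-(propan-2-yl)-3-[(triethylsilyl)oxy]-3,8a-dihydroazulen-1(2H)-one | O=C1C[C@@](O[Si](CC)(CC)CC)(C(C)C)C2=C(OC)C=C(C)C(OC)=CC12
F3 | step 9 | (3R,8aR)-3a,8-dibromo-6,8a-dimethyl-3-(propan-2-yl)-3-[(triethylsilyl)oxy]-1,2,3,3a,8,8a-hexahydroazulene-4,7-dione (bromide epimers) | C[C@]12CC[C@@](O[Si](CC)(CC)CC)(C(C)C)C1(Br)C(=O)C=C(C)C(=O)C2Br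
F4 | step 3 | (2E)-3-(2,5-dimethoxy-4-methylphenyl)-4-methylpent-2-en-1-ol | OC/C=C(/c1cc(OC)c(C)cc1OC)C(C)C
F5 | step 3 | [(2R,3R)-3-(2,5-dimethoxy-4-methylphenyl)-3-(propan-2-yl)oxiran-2-yl]methanol | OC[C@H]1O[C@]1(C(C)C)c1cc(OC)c(C)cc1OC
F6 | step 3 | (3R)-3-(2,5-dimethoxy-4-methylphenyl)-4-methylpentane-1,3-diol | OCC[C@@](O)(C(C)C)c1cc(OC)c(C)cc1OC
F7 | step 3 | (3R)-3-(2,5-dimethoxy-4-methylphenyl)-3-hydroxy-4-methylpentanoic acid | OC(=O)C[C@@](O)(C(C)C)c1cc(OC)c(C)cc1OC
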